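The target is disconnected at C4–C4a (chroman numbering). The feature exploited is the tertiary aryl ether O1–C2: it ties the two-carbon arm C3–C4, ending in an aldehyde, to the benzene ring directly beside C4a, so an iodine on C4a lies within reach of the C4 carbonyl. One catalytic asymmetric nickel/chromium aryl–aldehyde coupling then forms C4–C4a, closes the pyran ring and sets the (4R) carbinol. The precursor is 3-[2-iodo-4-methyl-3,5-bis(triisopropylsilyloxy)phenoxy]-3-methylbutanal, made from a symmetrical phenol so that no regiochemical choice arises. Silyl ethers permit a two-step entry to that phenol and a fluoride endgame, and C8 stays open for late acylation.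

Key step: step 6

Assumption 1: the ligand antipode named in step 6 is taken to give the (4R) carbinol; if a trial run shows the opposite sense, its mirror image (from D-valinol) is used with nothing else changed.

Assumption 2: N-methoxy-N-methyl-3-phenylpropanamide (12) is taken as a purchasable compound; chlorotriisopropylsilane, pinacolborane, N-iodosuccinimide and the other reagents are not numbered.

Design remark: triisopropylsilyl ethers are used on the two phenols for three reasons. They allow the symmetrical phenol to be made by sterically governed C–H borylation/oxidation, which benzyl ethers would not (their phenyl rings would be borylated). A Baeyer–Villiger entry from a 3,5-dialkoxy-4-methylbenzaldehyde is not relied on, because oxygens meta to the formyl carbon do not promote aryl migration. Fluoride removes them at the end without hydrogenolysis next to the benzylic C4 carbinol.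

Step 1
Reactants: 1 2-methylresorcinol
Product: 2 2,6-bis(triisopropylsilyloxy)toluene
Conditions: TIPSCl (2.4 equiv), imidazole (5 equiv), DMF, rt to 40 °C
Reagents that add atoms: chlorotriisopropylsilane, CC(C)[Si](Cl)(C(C)C)C(C)C
Why: Imidazole-promoted O-silylation of both phenols is routine, and the bulky, base-stable silyl ethers later shield the ring positions next to them and tolerate DBU, boranes and Grignard reagents (silyl ether formation).

Step 2
Reactants: 2 2,6-bis(triisopropylsilyloxy)toluene
Product: 4 4-methyl-3,5-bis(triisopropylsilyloxy)phenol, via arylboronate 3 (not isolated)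
Conditions: HBpin (1.5 equiv), [Ir(OMe)(cod)]2 (1.5 mol%), 4,4'-di-tert-butyl-2,2'-bipyridine (3 mol%), THF, 60 °C; then NaBO3·4H2O, THF/H2O, rt
Reagents that add atoms: sodium perborate, [Na+].[O-]OB=O
Why: Iridium-catalysed arene C–H borylation is governed by sterics, so only the ring hydrogen para to the methyl group (the one with no ortho substituent) should react, and perborate oxidation of the boronate in the same flask gives the symmetrical phenol (one-pot C–H borylation/oxidation).

Step 3
Reactants: 4 4-methyl-3,5-bis(triisopropylsilyloxy)phenol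
Product: 5 2-iodo-4-methyl-3,5-bis(triisopropylsilyloxy)phenol
Conditions: NIS (1.0 equiv, slow addition), CH2Cl2, −40 to 0 °C, dark
Reagents that add atoms: N-iodosuccinimide, O=C1CCC(=O)N1I
Why: In this electrophilic aromatic iodination the free phenol directs ortho, both ortho positions are equivalent by symmetry and the para position carries the methyl group, so one equivalent of reagent added slowly in the cold should give a single mono-iodide.

Step 4
Reactants: 5 2-iodo-4-methyl-3,5-bis(triisopropylsilyloxy)phenol; 6 3-chloro-3-methylbut-1-yne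
Product: 7 2-iodo-4-methyl-1-(2-methylbut-3-yn-2-yloxy)-3,5-bis(triisopropylsilyloxy)benzene
Conditions: 6 (1.5 equiv), CuCl2·2H2O (1 mol%), DBU (1.5 equiv), MeCN, 0 °C
Reagents that add atoms: none
Why: Copper-catalysed propargylic substitution of the tertiary chloride by the phenoxide is the standard way to aryl 1,1-dimethylpropargyl ethers and runs at 0 °C, well below the temperature of propargyl Claisen rearrangement or of copper-mediated coupling at the C–I bond.

Step 5
Reactants: 7 2-iodo-4-methyl-1-(2-methylbut-3-yn-2-yloxy)-3,5-bis(triisopropylsilyloxy)benzene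
Product: 9 3-[2-iodo-4-methyl-3,5-bis(triisopropylsilyloxy)phenoxy]-3-methylbutanal, via alkenyldicyclohexylborane 8 (not isolated)
Conditions: Cy2BH (1.2 equiv, from BH3·SMe2 and cyclohexene), THF, 0 °C; then 30% H2O2, pH 7 phosphate buffer, 0 °C; aldehyde used at once
Reagents that add atoms: hydrogen peroxide, OO
Why: Anti-Markovnikov hydroboration of the terminal alkyne with a bulky dialkylborane puts boron on the terminal carbon (the quaternary neighbour reinforces this), and buffered neutral peroxide oxidation gives the enol and hence the aldehyde without the base that would expel the aryloxide from a β-aryloxy aldehyde (alkyne hydroboration–oxidation).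

Step 6
Reactants: 9 3-[2-iodo-4-methyl-3,5-bis(triisopropylsilyloxy)phenoxy]-3-methylbutanal
Product: 10 (4R)-2,2,6-trimethyl-5,7-bis(triisopropylsilyloxy)chroman-4-ol
Conditions: CrCl2 (15 mol%), N-[2-((4S)-4-isopropyl-4,5-dihydrooxazol-2-yl)-6-methylphenyl]methanesulfonamide (17 mol%), 1,8-bis(dimethylamino)naphthalene (17 mol%), NiCl2(2,9-dimethyl-1,10-phenanthroline) (3 mol%), Mn powder (2 equiv), Cp2ZrCl2 (1.2 equiv), LiCl (2 equiv), MeCN, 0.02 M, rt; aq. NaHCO3 work-up
Reagents that add atoms: none
Why: Zerovalent nickel, generated from NiCl2(2,9-dimethyl-1,10-phenanthroline) by the reducing medium, inserts into the C4a–I bond, the aryl group is handed to trivalent chromium carrying the deprotonated sulfonamide–oxazoline ligand, and this arylchromium adds to the tethered aldehyde, after which Cp2ZrCl2 takes the alkoxide from chromium and Mn returns chromium to the divalent state. The closest known reaction type is the catalytic asymmetric Nozaki–Hiyama–Kishi coupling of organic halides with aldehydes, used here in its intramolecular aryl iodide variant. The pyran ring closes in the 6-exo-trig mode, C4a attacking the carbonyl carbon C4 across the O1–C2–C3 tether with the carbonyl oxygen left outside the ring. The C4 configuration is set by the chiral ligand on chromium, which differentiates the two faces of the coordinated aldehyde; the substrate has no other stereocentre, so control rests on the catalyst alone. The step needs chemoselectivity (C–I and CHO reacting, silyl ethers and the aryl ether untouched, no β-elimination of the aryloxide) and ring closure in preference to intermolecular coupling; the first is secured by the single iodine at C4a and the neutral, base-free medium, the second by the short O1–C2 tether with its C2 gem-dimethyl group and by moderate dilution.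

Step 7
Reactants: 10 (4R)-2,2,6-trimethyl-5,7-bis(triisopropylsilyloxy)chroman-4-ol
Product: 11 (4R)-8-iodo-2,2,6-trimethyl-5,7-bis(triisopropylsilyloxy)chroman-4-ol
Conditions: NIS (1.05 equiv), MeCN, 0 °C, dark
Reagents that add atoms: N-iodosuccinimide, O=C1CCC(=O)N1I
Why: C8 is the only free ring position and is activated by three oxygens (ortho to O1 and to the C7 silyl ether, para to the C5 silyl ether), so electrophilic aromatic iodination should occur there under neutral conditions that leave the acid-sensitive C4 carbinol alone.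

Step 8
Reactants: 11 (4R)-8-iodo-2,2,6-trimethyl-5,7-bis(triisopropylsilyloxy)chroman-4-ol; 12 N-methoxy-N-methyl-3-phenylpropanamide
Product: 14 1-[(4R)-4-hydroxy-2,2,6-trimethyl-5,7-bis(triisopropylsilyloxy)chroman-8-yl]-3-phenylpropan-1-one, via arylmagnesium alkoxide 13 (not isolated)
Conditions: MeMgCl (1.05 equiv), THF, −20 °C; iPrMgCl·LiCl (1.2 equiv), 0 °C; then 12 (1.5 equiv), 0 °C to rt; aq. NH4Cl
Reagents that add atoms: none
Why: Once the hydroxyl is masked as its magnesium alkoxide, iodine–magnesium exchange at C8 (helped by the two flanking oxygens) gives an arylmagnesium that adds once to the Weinreb amide, and the chelated adduct releases the ketone only on work-up, so neither protection of C4–OH nor a later oxidation is needed (halogen–magnesium exchange, Weinreb ketone synthesis).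

Step 9
Reactants: 14 1-[(4R)-4-hydroxy-2,2,6-trimethyl-5,7-bis(triisopropylsilyloxy)chroman-8-yl]-3-phenylpropan-1-one
Product: 15 1-[(4R)-4,5,7-trihydroxy-2,2,6-trimethylchroman-8-yl]-3-phenylpropan-1-one (the target)
Conditions: Bu4NF (3 equiv), AcOH (3 equiv), THF, 0 °C
Reagents that add atoms: none
Why: Buffered fluoride cleaves both aryl silyl ethers under non-acidic, non-reductive conditions, so the benzylic C4 carbinol (at risk of ionisation under acid or of C–O hydrogenolysis) and the ketone should be untouched and the C4 configuration kept (fluoride desilylation).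

Compound list
1 | 2-methylresorcinol (2-methylbenzene-1,3-diol) | Cc1c(O)cccc1O | starting material
2 | 2,6-bis(triisopropylsilyloxy)toluene | Cc1c(O[Si](C(C)C)(C(C)C)C(C)C)cccc1O[Si](C(C)C)(C(C)C)C(C)C | intermediate
3 | 2-[4-methyl-3,5-bis(triisopropylsilyloxy)phenyl]-4,4,5,5-tetramethyl-1,3,2-dioxaborolane | Cc1c(O[Si](C(C)C)(C(C)C)C(C)C)cc(B2OC(C)(C)C(C)(C)O2)cc1O[Si](C(C)C)(C(C)C)C(C)C | intermediate (not isolated)
4 | 4-methyl-3,5-bis(triisopropylsilyloxy)phenol | Cc1c(O[Si](C(C)C)(C(C)C)C(C)C)cc(O)cc1O[Si](C(C)C)(C(C)C)C(C)C | intermediate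
5 | 2-iodo-4-methyl-3,5-bis(triisopropylsilyloxy)phenol | Cc1c(O[Si](C(C)C)(C(C)C)C(C)C)cc(O)c(I)c1O[Si](C(C)C)(C(C)C)C(C)C | intermediate
6 | 3-chloro-3-methylbut-1-yne | CC(C)(Cl)C#C | starting material
7 | 2-iodo-4-methyl-1-(2-methylbut-3-yn-2-yloxy)-3,5-bis(triisopropylsilyloxy)benzene | Cc1c(O[Si](C(C)C)(C(C)C)C(C)C)cc(OC(C)(C)C#C)c(I)c1O[Si](C(C)C)(C(C)C)C(C)C | intermediate
8 | dicyclohexyl{(E)-3-[2-iodo-4-methyl-3,5-bis(triisopropylsilyloxy)phenoxy]-3-methylbut-1-enyl}borane | Cc1c(O[Si](C(C)C)(C(C)C)C(C)C)cc(OC(C)(C)/C=C/B(C2CCCCC2)C2CCCCC2)c(I)c1O[Si](C(C)C)(C(C)C)C(C)C | intermediate (not isolated)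
9 | 3-[2-iodo-4-methyl-3,5-bis(triisopropylsilyloxy)phenoxy]-3-methylbutanal | Cc1c(O[Si](C(C)C)(C(C)C)C(C)C)cc(OC(C)(C)CC=O)c(I)c1O[Si](C(C)C)(C(C)C)C(C)C | intermediate (key-step precursor)
10 | (4R)-2,2,6-trimethyl-5,7-bis(triisopropylsilyloxy)chroman-4-ol | Cc1c(O[Si](C(C)C)(C(C)C)C(C)C)cc2c(c1O[Si](C(C)C)(C(C)C)C(C)C)[C@H](O)CC(C)(C)O2 | intermediate (key-step product)
11 | (4R)-8-iodo-2,2,6-trimethyl-5,7-bis(triisopropylsilyloxy)chroman-4-ol | Cc1c(O[Si](C(C)C)(C(C)C)C(C)C)c(I)c2c(c1O[Si](C(C)C)(C(C)C)C(C)C)[C@H](O)CC(C)(C)O2 | intermediate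
12 | N-methoxy-N-methyl-3-phenylpropanamide | CON(C)C(=O)CCc1ccccc1 | starting material
13 | chloromagnesium (4R)-8-(chloromagnesio)-2,2,6-trimethyl-5,7-bis(triisopropylsilyloxy)chroman-4-olate | Cc1c(O[Si](C(C)C)(C(C)C)C(C)C)c([Mg]Cl)c2c(c1O[Si](C(C)C)(C(C)C)C(C)C)[C@H](O[Mg]Cl)CC(C)(C)O2 | intermediate (not isolated)
14 | 1-[(4R)-4-hydroxy-2,2,6-trimethyl-5,7-bis(triisopropylsilyloxy)chroman-8-yl]-3-phenylpropan-1-one | Cc1c(O[Si](C(C)C)(C(C)C)C(C)C)c(C(=O)CCc2ccccc2)c2c(c1O[Si](C(C)C)(C(C)C)C(C)C)[C@H](O)CC(C)(C)O2 | intermediate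
15 | 1-[(4R)-4,5,7-trihydroxy-2,2,6-trimethylchroman-8-yl]-3-phenylpropan-1-one | Cc1c(O)c(C(=O)CCc2ccccc2)c2c(c1O)[C@H](O)CC(C)(C)O2 | target

Total step count: 9. Longest linear sequence: 9 steps (1 to 15).

Steps most likely to fail

Step 6: poor facial selectivity at the aldehyde, or slow turnover of the ligated chromium at the crowded C4a position. The fallback sets out from aldehyde 9 and sets the stereocentre by ketone reduction instead of C–C bond formation. Closure without a chiral ligand (CrCl2 4 equiv, NiCl2 2 mol%, DMF, rt) should give racemic 2,2,6-trimethyl-5,7-bis(triisopropylsilyloxy)chroman-4-ol F1. Dess–Martin oxidation (NaHCO3, CH2Cl2) should give 2,2,6-trimethyl-5,7-bis(triisopropylsilyloxy)chroman-4-one F2. Corey–Bakshi–Shibata reduction ((S)-2-methyl-CBS-oxazaborolidine 10 mol%, BH3·SMe2, THF, −20 °C), with the aryl ring as the large group, is expected to deliver the (4R)-alcohol, and the route is rejoined at 10.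

Step 5: loss of the aryloxide by β-elimination during the oxidative work-up or on handling of the aldehyde. The fallback sets out from alkyne 7 and reaches the aldehyde through a stable alcohol, oxidised without base just before use. The same alkenylborane 8 is protonolysed with AcOH to 2-iodo-4-methyl-1-(2-methylbut-3-en-2-yloxy)-3,5-bis(triisopropylsilyloxy)benzene F3. Hydroboration with 9-BBN (THF, rt) gives the B-alkyl-9-borabicyclononane adduct F4 (not isolated), and NaBO3·4H2O oxidation gives 3-[2-iodo-4-methyl-3,5-bis(triisopropylsilyloxy)phenoxy]-3-methylbutan-1-ol F5, which can be stored. Dess–Martin oxidation (NaHCO3, CH2Cl2, 0 °C) then releases the aldehyde immediately before step 6, and the route is rejoined at 9.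

Step 8: failure of the crowded, alkoxide-bearing arylmagnesium to add to the amide, ending in protonation at C8. The fallback sets out from iodide 11 and uses a smaller, more electrophilic carbonyl partner. TESCl/imidazole (DMF, rt) gives (4R)-8-iodo-2,2,6-trimethyl-4-(triethylsilyloxy)-5,7-bis(triisopropylsilyloxy)chroman F6. Exchange with iPrMgCl·LiCl (THF, 0 °C) gives the C8 arylmagnesium chloride F7 (not isolated), which adds to 3-phenylpropanal to give 1-[(4R)-2,2,6-trimethyl-4-(triethylsilyloxy)-5,7-bis(triisopropylsilyloxy)chroman-8-yl]-3-phenylpropan-1-ol F8 as a mixture of epimers at the new carbinol. Dess–Martin oxidation gives 1-[(4R)-2,2,6-trimethyl-4-(triethylsilyloxy)-5,7-bis(triisopropylsilyloxy)chroman-8-yl]-3-phenylpropan-1-one F9. Bu4NF/AcOH (THF, 0 °C) removes all three silyl groups, and the route is rejoined at the target 15.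

Further compounds
F1 | step 6 | racemic 2,2,6-trimethyl-5,7-bis(triisopropylsilyloxy)chroman-4-ol | Cc1c(O[Si](C(C)C)(C(C)C)C(C)C)cc2c(c1O[Si](C(C)C)(C(C)C)C(C)C)C(O)CC(C)(C)O2
F2 | step 6 | 2,2,6-trimethyl-5,7-bis(triisopropylsilyloxy)chroman-4-one | Cc1c(O[Si](C(C)C)(C(C)C)C(C)C)cc2c(c1O[Si](C(C)C)(C(C)C)C(C)C)C(=O)CC(C)(C)O2
F3 | step 5 | 2-iodo-4-methyl-1-(2-methylbut-3-en-2-yloxy)-3,5-bis(triisopropylsilyloxy)benzene | Cc1c(O[Si](C(C)C)(C(C)C)C(C)C)cc(OC(C)(C)C=C)c(I)c1O[Si](C(C)C)(C(C)C)C(C)C
F4 | step 5 | 9-{3-[2-iodo-4-methyl-3,5-bis(triisopropylsilyloxy)phenoxy]-3-methylbutyl}-9-borabicyclo[3.3.1]nonane | Cc1c(O[Si](C(C)C)(C(C)C)C(C)C)cc(OC(C)(C)CCB2C3CCCC2CCC3)c(I)c1O[Si](C(C)C)(C(C)C)C(C)C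
F5 | step 5 | 3-[2-iodo-4-methyl-3,5-bis(triisopropylsilyloxy)phenoxy]-3-methylbutan-1-ol | Cc1c(O[Si](C(C)C)(C(C)C)C(C)C)cc(OC(C)(C)CCO)c(I)c1O[Si](C(C)C)(C(C)C)C(C)C
F6 | step 8 | (4R)-8-iodo-2,2,6-trimethyl-4-(triethylsilyloxy)-5,7-bis(triisopropylsilyloxy)chroman | Cc1c(O[Si](C(C)C)(C(C)C)C(C)C)c(I)c2c(c1O[Si](C(C)C)(C(C)C)C(C)C)[C@H](O[Si](CC)(CC)CC)CC(C)(C)O2
F7 | step 8 | [(4R)-2,2,6-trimethyl-4-(triethylsilyloxy)-5,7-bis(triisopropylsilyloxy)chroman-8-yl]magnesium chloride | Cc1c(O[Si](C(C)C)(C(C)C)C(C)C)c([Mg]Cl)c2c(c1O[Si](C(C)C)(C(C)C)C(C)C)[C@H](O[Si](CC)(CC)CC)CC(C)(C)O2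
F8 | step 8 | 1-[(4R)-2,2,6-trimethyl-4-(triethylsilyloxy)-5,7-bis(triisopropylsilyloxy)chroman-8-yl]-3-phenylpropan-1-ol (epimer mixture at the carbinol) | Cc1c(O[Si](C(C)C)(C(C)C)C(C)C)c(C(O)CCc2ccccc2)c2c(c1O[Si](C(C)C)(C(C)C)C(C)C)[C@H](O[Si](CC)(CC)CC)CC(C)(C)O2
F9 | step 8 | 1-[(4R)-2,2,6-trimethyl-4-(triethylsilyloxy)-5,7-bis(triisopropylsilyloxy)chroman-8-yl]-3-phenylpropan-1-one | Cc1c(O[Si](C(C)C)(C(C)C)C(C)C)c(C(=O)CCc2ccccc2)c2c(c1O[Si](C(C)C)(C(C)C)C(C)C)[C@H](O[Si](CC)(CC)CC)CC(C)(C)O2
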